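**Strategy.** The route rests on cutting the O2–C3 bond of the 1,2-dioxolane ring. The key step exploits the quaternary ring carbon C3 and its two-carbon arm C2–C1: in the precursor, C3, C2, C1 and a temporary oxygen form a 2-methyloxetane, tethered through C4 to a tertiary hydroperoxide at C5. Acid-promoted 5-exo-tet attack of the hydroperoxide opens the oxetane at C3 with inversion. This closes the dioxolane, fixes C3 from a Sharpless-derived stereocenter and frees C1 as an alcohol that is oxidised to the acid. The precursor comes from a chiral bromoallyl oxetane, a chiral-pool side chain (Negishi coupling) and a Co(acac)2-catalysed hydrosilylperoxidation.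

Key step: step 10

Assumption: 11 and 12 are taken as purchasable; step 8 is not expected to control C5, so both C5 epimers are carried to step 10 and separated there as cis and trans ring isomers.

Step 1
Reactants: 1 2,3-dibromoprop-1-ene; 2 ethynylmagnesium bromide
Product: 3 2-bromopent-1-en-4-yne
Conditions: CuBr·SMe2 (5 mol %), THF, 0 °C to rt, 2 in excess
Reagents that add atoms: none
Why: Copper-catalysed SN2 coupling of an alkynyl Grignard reagent with an allylic bromide, in which the vinylic bromide is inert and the excess acetylide suppresses double allylation.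

Step 2
Reactants: 3 2-bromopent-1-en-4-yne
Product: 6 (2E)-5-bromo-3-methylhexa-2,5-dien-1-ol, via alkenyldimethylalane 4 (not isolated), via lithium alkenyltrimethylaluminate 5 (not isolated)
Conditions: AlMe3, Cp2ZrCl2 (20 mol %), CH2Cl2, 0 °C to rt; volatiles removed; MeLi, THF, −78 °C; (CH2O)n, −78 °C to rt
Reagents that add atoms: trimethylaluminium C[Al](C)C; formaldehyde (as paraformaldehyde) C=O
Why: Negishi Cp2ZrCl2-catalysed carboalumination adds methyl and aluminium syn across the terminal alkyne with aluminium at the terminal carbon, which fixes the E trisubstituted alkene, and the aluminate formed with MeLi (which should not exchange with the vinylic bromide) is hydroxymethylated by formaldehyde with retention of geometry.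

Step 3
Reactants: 6 (2E)-5-bromo-3-methylhexa-2,5-dien-1-ol
Product: 7 [(2S,3S)-3-(2-bromoprop-2-en-1-yl)-3-methyloxiran-2-yl]methanol
Conditions: Ti(OiPr)4 (10 mol %), L-(+)-diisopropyl tartrate (12 mol %), t-BuOOH, 4 Å molecular sieves, CH2Cl2, −20 °C
Reagents that add atoms: tert-butyl hydroperoxide CC(C)(C)OO
Why: Sharpless asymmetric epoxidation of an E-3,3-disubstituted allylic alcohol, in which the L-(+)-tartrate should deliver oxygen to the face that gives the (2S,3S)-epoxide as with geraniol, setting the oxygen-bearing C3 stereocenter (inverted later), while the electron-poor bromoalkene is left alone.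

Step 4
Reactants: 7 [(2S,3S)-3-(2-bromoprop-2-en-1-yl)-3-methyloxiran-2-yl]methanol
Product: 8 (3R)-5-bromo-3-methylhex-5-ene-1,3-diol
Conditions: NaAlH2(OCH2CH2OCH3)2, THF, 0 °C to rt; Rochelle salt work-up
Reagents that add atoms: none
Why: Hydroxyl-directed hydride opening of a 2,3-epoxy alcohol at C2 gives the 1,3-diol and leaves the tertiary C–O stereocenter untouched.

Step 5
Reactants: 8 (3R)-5-bromo-3-methylhex-5-ene-1,3-diol
Product: 10 (2R)-2-(2-bromoprop-2-en-1-yl)-2-methyloxetane, via primary tosylate 9 (not isolated)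
Conditions: TsCl, Et3N, DMAP (cat.), CH2Cl2, 0 °C; aqueous work-up; NaH, THF, 0 °C to rt
Reagents that add atoms: none
Why: Selective sulfonylation of the primary alcohol followed by intramolecular Williamson etherification (4-exo-tet) by the tertiary alkoxide closes the oxetane with retention at the tertiary carbon, whose C–O bond is not broken.

Step 6
Reactants: 11 (7-bromoheptyl)benzene; 12 (2S)-1-bromo-3-chloro-2-methylpropane
Product: 14 [(9R)-10-chloro-9-methyldecyl]benzene, via Grignard reagent 13 (not isolated)
Conditions: Mg, THF, rt; then 12, Li2CuCl4 (3 mol %), THF, −20 °C to rt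
Reagents that add atoms: none
Why: Li2CuCl4-catalysed alkyl–alkyl Grignard cross-coupling takes place at the C–Br bond much faster than at C–Cl, and the stereocenter next to the reacting carbon is not touched.

Step 7
Reactants: 14 [(9R)-10-chloro-9-methyldecyl]benzene; 10 (2R)-2-(2-bromoprop-2-en-1-yl)-2-methyloxetane
Product: 17 (2S)-2-methyl-2-[(4R)-4-methyl-2-methylidene-12-phenyldodecyl]oxetane, via Grignard reagent 15 (not isolated), via alkylzinc chloride 16 (not isolated)
Conditions: Mg, THF, reflux; ZnCl2, THF, 0 °C; then 10, Pd(dppf)Cl2 (5 mol %), THF, 50 °C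
Reagents that add atoms: none
Why: Negishi coupling of a primary alkylzinc chloride with a 2-bromo-1-alkene under Pd(dppf)Cl2, whose wide bite angle favours reductive elimination over beta-hydride elimination, with the oxetane and both stereocenters as spectators (the oxetane descriptor changes only because the substituent priorities change).

Step 8
Reactants: 17 (2S)-2-methyl-2-[(4R)-4-methyl-2-methylidene-12-phenyldodecyl]oxetane
Product: 18 triethyl({(2R,4R)-2,4-dimethyl-1-[(2R)-2-methyloxetan-2-yl]-12-phenyldodecan-2-yl}peroxy)silane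
Conditions: Co(acac)2 (10 mol %), Et3SiH, O2 (1 atm), 1,2-dichloroethane, rt
Reagents that add atoms: dioxygen O=O; triethylsilane CC[SiH](CC)CC
Why: Mukaiyama–Isayama hydrosilylperoxidation, in which hydrogen-atom transfer from a Co–H species to the CH2 terminus gives the tertiary C5 radical that is trapped by O2 and silylated, so the methylidene becomes the C5 methyl and the peroxide sits at C5; no facial bias is expected, so 18 should form together with its C5 epimer and the pair is carried on.

Step 9
Reactants: 18 triethyl({(2R,4R)-2,4-dimethyl-1-[(2R)-2-methyloxetan-2-yl]-12-phenyldodecan-2-yl}peroxy)silane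
Product: 19 (2R,4R)-2,4-dimethyl-1-[(2R)-2-methyloxetan-2-yl]-12-phenyldodecan-2-yl hydroperoxide
Conditions: Bu4NF, AcOH, THF, 0 °C
Reagents that add atoms: none
Why: Fluoride-mediated desilylation cleaves the O–Si bond of the silyl peroxide, and the acetic acid buffer keeps the hydroperoxide and the oxetane away from strong base or acid.

Step 10
Reactants: 19 (2R,4R)-2,4-dimethyl-1-[(2R)-2-methyloxetan-2-yl]-12-phenyldodecan-2-yl hydroperoxide
Product: 20 2-[(3S,5R)-3,5-dimethyl-5-[(2R)-2-methyl-10-phenyldecyl]-1,2-dioxolan-3-yl]ethan-1-ol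
Conditions: TMSOTf (0.2 equiv), Et2O, −78 to 0 °C; Et3N, aq. NaHCO3; chromatographic removal of the trans ring isomer
Reagents that add atoms: none
Why: The silyl triflate (or the triflic acid it releases) activates the oxetane oxygen, and the terminal oxygen of the C5 hydroperoxide attacks the tertiary oxetane carbon (the future C3) from the rear, so the O2–C3 bond forms with inversion and the oxetane oxygen is released as the primary alcohol on C1. The closest known reaction type is the Lewis acid mediated opening of 2,2-disubstituted oxetanes by hydrogen peroxide or alkyl hydroperoxides at the tertiary carbon with inversion, run here within one molecule. The 1,2-dioxolane closes in the 5-exo-tet mode, the breaking C–O bond lying outside the new ring. C3 is the only new stereocenter and is controlled by the oxetane stereocenter set in the Sharpless epoxidation of step 3, inverted once here (its descriptor in 20 is S only because C4 outranks the CH2CH2OH arm; it becomes R in the acid). The step needs attack at the tertiary oxetane carbon rather than at the oxetane CH2, which the five-membered transition state and the greater positive charge at the tertiary carbon should secure, and it needs substitution with inversion rather than free ionisation, which low temperature, ether solvent and the tethered alpha-effect nucleophile favour. Both C5 epimers of 19 should cyclise, so the 3,5-cis-dimethyl product 20 is separated at this point from its trans ring isomer.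

Step 11
Reactants: 20 2-[(3S,5R)-3,5-dimethyl-5-[(2R)-2-methyl-10-phenyldecyl]-1,2-dioxolan-3-yl]ethan-1-ol
Product: 21 2-[(3R,5R)-3,5-dimethyl-5-[(2R)-2-methyl-10-phenyldecyl]-1,2-dioxolan-3-yl]acetic acid
Conditions: TEMPO (20 mol %), PhI(OAc)2 (2.2 equiv), MeCN/H2O, rt
Reagents that add atoms: water O
Why: TEMPO/PhI(OAc)2 oxidation in aqueous acetonitrile takes the primary alcohol through the aldehyde hydrate to the carboxylic acid without touching the dialkyl peroxide or the quaternary stereocenters.

**Compound list**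

1 | 2,3-dibromoprop-1-ene | C=C(Br)CBr | starting material
2 | ethynylmagnesium bromide | C#C[Mg]Br | starting material
3 | 2-bromopent-1-en-4-yne | C=C(Br)CC#C | intermediate
4 | [(1E)-4-bromo-2-methylpenta-1,4-dien-1-yl]dimethylalumane | C=C(Br)C/C(C)=C/[Al](C)C | intermediate
5 | lithium [(1E)-4-bromo-2-methylpenta-1,4-dien-1-yl]trimethylaluminate | [Li+].C=C(Br)C/C(C)=C/[Al-](C)(C)C | intermediate
6 | (2E)-5-bromo-3-methylhexa-2,5-dien-1-ol | C=C(Br)C/C(C)=C/CO | intermediate
7 | [(2S,3S)-3-(2-bromoprop-2-en-1-yl)-3-methyloxiran-2-yl]methanol | C=C(Br)C[C@]1(C)O[C@H]1CO | intermediate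
8 | (3R)-5-bromo-3-methylhex-5-ene-1,3-diol | C=C(Br)C[C@@](O)(C)CCO | intermediate
9 | (3R)-5-bromo-3-hydroxy-3-methylhex-5-en-1-yl 4-methylbenzenesulfonate | C=C(Br)C[C@@](O)(C)CCOS(=O)(=O)c1ccc(C)cc1 | intermediate
10 | (2R)-2-(2-bromoprop-2-en-1-yl)-2-methyloxetane | C=C(Br)C[C@@]1(C)CCO1 | intermediate
11 | (7-bromoheptyl)benzene | BrCCCCCCCc1ccccc1 | starting material
12 | (2S)-1-bromo-3-chloro-2-methylpropane | C[C@H](CBr)CCl | starting material
13 | (7-phenylheptyl)magnesium bromide | Br[Mg]CCCCCCCc1ccccc1 | intermediate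
14 | [(9R)-10-chloro-9-methyldecyl]benzene | C[C@H](CCCCCCCCc1ccccc1)CCl | intermediate
15 | [(2R)-2-methyl-10-phenyldecyl]magnesium chloride | C[C@H](CCCCCCCCc1ccccc1)C[Mg]Cl | intermediate
16 | [(2R)-2-methyl-10-phenyldecyl]zinc chloride | C[C@H](CCCCCCCCc1ccccc1)C[Zn]Cl | intermediate
17 | (2S)-2-methyl-2-[(4R)-4-methyl-2-methylidene-12-phenyldodecyl]oxetane | C=C(C[C@H](C)CCCCCCCCc1ccccc1)C[C@@]1(C)CCO1 | intermediate
18 | triethyl({(2R,4R)-2,4-dimethyl-1-[(2R)-2-methyloxetan-2-yl]-12-phenyldodecan-2-yl}peroxy)silane | C[C@H](CCCCCCCCc1ccccc1)C[C@](OO[Si](CC)(CC)CC)(C)C[C@@]1(C)CCO1 | intermediate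
19 | (2R,4R)-2,4-dimethyl-1-[(2R)-2-methyloxetan-2-yl]-12-phenyldodecan-2-yl hydroperoxide | C[C@H](CCCCCCCCc1ccccc1)C[C@](OO)(C)C[C@@]1(C)CCO1 | intermediate
20 | 2-[(3S,5R)-3,5-dimethyl-5-[(2R)-2-methyl-10-phenyldecyl]-1,2-dioxolan-3-yl]ethan-1-ol | C[C@H](CCCCCCCCc1ccccc1)C[C@]1(C)C[C@](C)(CCO)OO1 | intermediate
21 | 2-[(3R,5R)-3,5-dimethyl-5-[(2R)-2-methyl-10-phenyldecyl]-1,2-dioxolan-3-yl]acetic acid | C[C@H](CCCCCCCCc1ccccc1)C[C@]1(C)C[C@](C)(CC(=O)O)OO1 | target

**Step count.** Total: 11 steps. Longest linear sequence: 10 steps (steps 1–5 and 7–11, from 2,3-dibromoprop-1-ene).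

**Steps most likely to fail**

Step 10. The activated oxetane may ionise to a free tertiary cation, which would erode the inversion at C3 and divert material to elimination. The acid may also trigger Hock-type cleavage of the tertiary hydroperoxide. The fallback sets out from 7 and comes back at 21; it keeps the same O2–C3 closure but runs it on the epoxide under base, where no cation can form.
- 7 is silylated (TBSCl, imidazole, DMF) to tert-butyl{[(2S,3S)-3-(2-bromoprop-2-en-1-yl)-3-methyloxiran-2-yl]methoxy}dimethylsilane F1.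
- Negishi coupling with zinc reagent 16 (made from 14 as in step 7) gives tert-butyldimethyl{[(2S,3S)-3-methyl-3-[(4R)-4-methyl-2-methylidene-12-phenyldodecyl]oxiran-2-yl]methoxy}silane F2.
- Co(acac)2/Et3SiH/O2 gives tert-butyl{[(2S,3S)-3-{(2R,4R)-2,4-dimethyl-12-phenyl-2-[(triethylsilyl)peroxy]dodecyl}-3-methyloxiran-2-yl]methoxy}dimethylsilane F3, again with its C5 epimer.
- Bu4NF in THF removes both silyl groups, and the peroxide anion should open the epoxide at its tertiary carbon (5-exo-tet, inversion at C3) to (1S)-1-{(3R,5R)-3,5-dimethyl-5-[(2R)-2-methyl-10-phenyldecyl]-1,2-dioxolan-3-yl}ethane-1,2-diol F4, which is separated from its trans ring isomer.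
- NaIO4 cleaves the diol to (3R,5R)-3,5-dimethyl-5-[(2R)-2-methyl-10-phenyldecyl]-1,2-dioxolane-3-carbaldehyde F5.
- Wittig reaction with Ph3P=CHOCH3 gives (3R,5R)-3-(2-methoxyethenyl)-3,5-dimethyl-5-[(2R)-2-methyl-10-phenyldecyl]-1,2-dioxolane F6.
- Hg(OAc)2 in aqueous THF hydrolyses the enol ether to 2-{(3R,5R)-3,5-dimethyl-5-[(2R)-2-methyl-10-phenyldecyl]-1,2-dioxolan-3-yl}acetaldehyde F7.
- Pinnick oxidation (NaClO2, NaH2PO4, 2-methylbut-2-ene) gives 21.

Step 2. The skipped enyne may isomerise, the alkenyl group may transfer poorly from the aluminate to formaldehyde, or the organolithium may attack the vinylic bromide during aluminate formation. The fallback sets out from 3 and comes back at 6. After the same carboalumination, alane 4 is trapped directly with ethyl chloroformate, with no organolithium, to give ethyl (2E)-5-bromo-3-methylhexa-2,5-dienoate F8. Reduction with i-Bu2AlH in CH2Cl2 at −78 °C returns 6.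

Step 7. The alkylpalladium intermediate may undergo beta-hydride elimination and chain isomerisation, and the magnesium and zinc halides may open the oxetane by halide attack. The fallback sets out from 14 and comes back at 17. Grignard reagent 15 is treated with B-methoxy-9-borabicyclo[3.3.1]nonane to give 9-[(2S)-2-methyl-10-phenyldecyl]-9-borabicyclo[3.3.1]nonane F9 (descriptor changed by priorities only). A B-alkyl Suzuki–Miyaura coupling with 10 (Pd(dppf)Cl2, K3PO4, THF/H2O, 60 °C) then gives 17 under basic, Lewis-acid-free conditions.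

Further compounds
F1 | step 10 | tert-butyl{[(2S,3S)-3-(2-bromoprop-2-en-1-yl)-3-methyloxiran-2-yl]methoxy}dimethylsilane | C=C(Br)C[C@]1(C)O[C@H]1CO[Si](C)(C)C(C)(C)C
F2 | step 10 | tert-butyldimethyl{[(2S,3S)-3-methyl-3-[(4R)-4-methyl-2-methylidene-12-phenyldodecyl]oxiran-2-yl]methoxy}silane | C=C(C[C@H](C)CCCCCCCCc1ccccc1)C[C@]1(C)O[C@H]1CO[Si](C)(C)C(C)(C)C
F3 | step 10 | tert-butyl{[(2S,3S)-3-{(2R,4R)-2,4-dimethyl-12-phenyl-2-[(triethylsilyl)peroxy]dodecyl}-3-methyloxiran-2-yl]methoxy}dimethylsilane | C[C@H](CCCCCCCCc1ccccc1)C[C@](OO[Si](CC)(CC)CC)(C)C[C@]1(C)O[C@H]1CO[Si](C)(C)C(C)(C)C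
F4 | step 10 | (1S)-1-{(3R,5R)-3,5-dimethyl-5-[(2R)-2-methyl-10-phenyldecyl]-1,2-dioxolan-3-yl}ethane-1,2-diol | C[C@H](CCCCCCCCc1ccccc1)C[C@]1(C)C[C@](C)([C@@H](O)CO)OO1
F5 | step 10 | (3R,5R)-3,5-dimethyl-5-[(2R)-2-methyl-10-phenyldecyl]-1,2-dioxolane-3-carbaldehyde | C[C@H](CCCCCCCCc1ccccc1)C[C@]1(C)C[C@](C)(C=O)OO1
F6 | step 10 | (3R,5R)-3-(2-methoxyethenyl)-3,5-dimethyl-5-[(2R)-2-methyl-10-phenyldecyl]-1,2-dioxolane | C[C@H](CCCCCCCCc1ccccc1)C[C@]1(C)C[C@](C)(C=COC)OO1
F7 | step 10 | 2-{(3R,5R)-3,5-dimethyl-5-[(2R)-2-methyl-10-phenyldecyl]-1,2-dioxolan-3-yl}acetaldehyde | C[C@H](CCCCCCCCc1ccccc1)C[C@]1(C)C[C@](C)(CC=O)OO1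
F8 | step 2 | ethyl (2E)-5-bromo-3-methylhexa-2,5-dienoate | C=C(Br)C/C(C)=C/C(=O)OCC
F9 | step 7 | 9-[(2S)-2-methyl-10-phenyldecyl]-9-borabicyclo[3.3.1]nonane | C[C@H](CCCCCCCCc1ccccc1)CB1C2CCCC1CCC2
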